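## Retrosynthetic overview

1. The butenolide is made last, from a 3‑substituted furan by singlet‑oxygen [4+2] addition, base fragmentation and borohydride reduction; the furan is bought as furan‑3‑carbaldehyde.
2. The C(sp3)–C(sp2) bond next to the hydroxymethyl alkene is made by B‑alkyl Suzuki coupling of a homoallyl borane (left half) with an (E)‑2‑iodoallylic diol (right half); the alkene geometry comes from syn‑hydrostannation/iodination of a propargylic diol.
3. Right half: the carbinol stereocentre is set by catalytic asymmetric propargylation of furan‑3‑carbaldehyde, followed by hydroxymethylation of the alkyne.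
4. Left half: the E‑trisubstituted alkene is made by Zr‑catalysed methylalumination and vinylation of a terminal alkyne.
5. The cyclohexene ring is formed first, by proton‑triggered head‑to‑tail cation–olefin cyclisation of an acyclic geranyl–propyne dienyne; the alkyne is the masked alkene, so the cascade has to stop after one ring.

Assumption: (R)‑TRIP gives Re‑face propargylation of furan‑3‑carbaldehyde, as it does with aryl aldehydes; if the rotation of the product shows the opposite sense, (S)‑TRIP is used.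

## Route

Step 1
Reactants: 1 geranyl bromide, (2E)-1-bromo-3,7-dimethylocta-2,6-diene; 2 propyne
Product: 4 (5E)-6,10-dimethylundeca-5,9-dien-1-yne, via 1,3-dilithiopropyne 3 (not isolated)
Conditions: n-BuLi (2 equiv), TMEDA, Et2O–hexane, −78 °C → rt; then 1, −78 °C → rt; H2O
Reagents that add atoms: none
Why: The sp3 carbanion of 1,3‑dilithiopropyne is far more nucleophilic than its acetylide end and displaces the primary allylic bromide by SN2 without touching the (E)‑alkene, leaving a lithium acetylide that is protonated on quench (propargyl dianion alkylation).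

Step 2
Reactants: 4 (5E)-6,10-dimethylundeca-5,9-dien-1-yne
Product: 6 2-(but-3-yn-1-yl)-1,3,3-trimethylcyclohex-1-ene, via tertiary cyclohexyl cation 5 (not isolated)
Conditions: ClSO3H (3 equiv), 2-nitropropane, −78 °C; Et3N, then aq. NaHCO3
Reagents that add atoms: none
Why: Biomimetic proton‑initiated cation–olefin (head‑to‑tail) monocyclisation: Markovnikov protonation of the terminal isopropylidene, 6‑endo capture by the C5=C6 alkene (whose geometry is irrelevant) and E1 loss of H+ from cation 5 give the tetrasubstituted β‑olefin, the thermodynamic isomer (minor α/γ isomers are separable on AgNO3–silica); the cascade cannot continue because the only remaining π‑bond is a terminal alkyne that would have to form a vinyl cation, and no stereocentre is formed.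

Step 3
Reactants: 6 2-(but-3-yn-1-yl)-1,3,3-trimethylcyclohex-1-ene
Product: 8 1,3,3-trimethyl-2-[(3E)-3-methylhexa-3,5-dien-1-yl]cyclohex-1-ene, via alkenylalane 7 (not isolated)
Conditions: Me3Al, Cp2ZrCl2 (cat.), (CH2Cl)2, rt; then CH2=CHBr, ZnCl2 (cat.), Pd(PPh3)4 (cat.), THF, rt
Reagents that add atoms: trimethylaluminium, C[Al](C)C; vinyl bromide, C=CBr
Why: Negishi Zr‑catalysed syn‑methylalumination of the terminal alkyne (methyl to the internal carbon, aluminium to the terminus, ring alkene inert) followed by Pd/Zn‑catalysed alkenyl–alkenyl Negishi coupling with retention fixes the E‑trisubstituted alkene.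

Step 4
Reactants: 9 furan-3-carbaldehyde; 10 allenylboronic acid pinacol ester, 4,4,5,5-tetramethyl-2-(propa-1,2-dien-1-yl)-1,3,2-dioxaborolane
Product: 11 (1R)-1-(furan-3-yl)but-3-yn-1-ol
Conditions: (R)-TRIP (5 mol%), 4 Å MS, toluene, −20 °C → rt; aqueous work-up
Reagents that add atoms: none
Why: Chiral phosphoric acid‑catalysed asymmetric propargylation, in which the allenylboronate adds by SE2' through a closed six‑membered transition state held by the catalyst so that Re‑face attack sets the (R)‑carbinol.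

Step 5
Reactants: 11 (1R)-1-(furan-3-yl)but-3-yn-1-ol
Product: 13 (5R)-5-(furan-3-yl)pent-2-yne-1,5-diol, via dilithio dianion 12 (not isolated)
Conditions: n-BuLi (2.1 equiv), THF, −78 → 0 °C; (CH2O)n, 0 °C → rt; H2O
Reagents that add atoms: paraformaldehyde (as formaldehyde), C=O
Why: Two equivalents of base give the O,C‑dianion, whose acetylide carbon adds to formaldehyde (acetylide hydroxymethylation); the carbinol centre is not touched.

Step 6
Reactants: 13 (5R)-5-(furan-3-yl)pent-2-yne-1,5-diol
Product: 15 (2E,5R)-5-(furan-3-yl)-2-iodopent-2-ene-1,5-diol, via vinylstannane 14 (not isolated)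
Conditions: Bu3SnH, PdCl2(PPh3)2 (cat.), THF, 0 °C → rt; then I2, CH2Cl2, 0 °C
Reagents that add atoms: iodine, II
Why: Pd‑catalysed syn‑hydrostannation puts tin on the alkyne carbon next to the propargylic CH2OH and hydrogen on the other carbon, and iododestannylation with retention gives the vinyl iodide in which CH2OH is cis to the CH2CH(OH) arm, which is the alkene geometry of the target.

Step 7
Reactants: 8 1,3,3-trimethyl-2-[(3E)-3-methylhexa-3,5-dien-1-yl]cyclohex-1-ene; 15 (2E,5R)-5-(furan-3-yl)-2-iodopent-2-ene-1,5-diol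
Product: 17 (2Z,5R)-5-(furan-3-yl)-2-[(3E)-4-methyl-6-(2,6,6-trimethylcyclohex-1-en-1-yl)hex-3-en-1-yl]pent-2-ene-1,5-diol, via B-alkyl-9-BBN 16 (not isolated)
Conditions: 8, 9-BBN, THF, rt; then 15, PdCl2(dppf) (cat.), AsPh3, Cs2CO3, DMF–H2O, rt
Reagents that add atoms: none
Why: 9‑BBN hydroborates only the monosubstituted terminus of the diene (anti‑Markovnikov), and B‑alkyl Suzuki–Miyaura coupling joins this sp3 carbon to the vinyl iodide with retention, giving the (Z)‑2‑alkyl allylic diol without protecting groups.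

Step 8
Reactants: 17 (2Z,5R)-5-(furan-3-yl)-2-[(3E)-4-methyl-6-(2,6,6-trimethylcyclohex-1-en-1-yl)hex-3-en-1-yl]pent-2-ene-1,5-diol
Product: 20 4-[(1R,3Z,7E)-1-hydroxy-4-(hydroxymethyl)-8-methyl-10-(2,6,6-trimethylcyclohex-1-en-1-yl)deca-3,7-dien-1-yl]furan-2(5H)-one, via furan endoperoxide 18 (not isolated), via γ-hydroxybutenolide 19 (not isolated)
Conditions: O2, hν, tetraphenylporphyrin (cat.), i-Pr2NEt, CH2Cl2, −78 °C; then NaBH4, EtOH, 0 °C; 1 M HCl
Reagents that add atoms: oxygen, O=O
Why: Biomimetic furan oxidation: the electron‑rich furan undergoes [4+2] cycloaddition with singlet oxygen faster than the tri‑ and tetrasubstituted alkenes at −78 °C, the hindered amine removes the less hindered bridgehead hydrogen (Kornblum–DeLaMare) to give the 4‑substituted 5‑hydroxybutenolide, and borohydride reduction of its open aldehyde form followed by acid lactonisation leaves the butenolide, with the (R)‑carbinol untouched.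

## Compound list

1 | geranyl bromide, (2E)-1-bromo-3,7-dimethylocta-2,6-diene | CC(C)=CCC/C(C)=C/CBr | starting material
2 | propyne | CC#C | starting material
3 | 1,3-dilithiopropyne | [Li]CC#C[Li] | intermediate
4 | (5E)-6,10-dimethylundeca-5,9-dien-1-yne | CC(C)=CCC/C(C)=C/CCC#C | intermediate
5 | 2-(but-3-yn-1-yl)-1,3,3-trimethylcyclohexyl cation | C[C+]1CCCC(C)(C)C1CCC#C | intermediate
6 | 2-(but-3-yn-1-yl)-1,3,3-trimethylcyclohex-1-ene | CC1=C(CCC#C)C(C)(C)CCC1 | intermediate
7 | dimethyl[(1E)-2-methyl-4-(2,6,6-trimethylcyclohex-1-en-1-yl)but-1-en-1-yl]alumane | CC1=C(CC/C(C)=C/[Al](C)C)C(C)(C)CCC1 | intermediate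
8 | 1,3,3-trimethyl-2-[(3E)-3-methylhexa-3,5-dien-1-yl]cyclohex-1-ene | CC1=C(CC/C(C)=C/C=C)C(C)(C)CCC1 | intermediate
9 | furan-3-carbaldehyde | O=Cc1ccoc1 | starting material
10 | allenylboronic acid pinacol ester | C=C=CB1OC(C)(C)C(C)(C)O1 | starting material
11 | (1R)-1-(furan-3-yl)but-3-yn-1-ol | C#CC[C@@H](O)c1ccoc1 | intermediate
12 | dilithium salt (alkoxide and acetylide) of (1R)-1-(furan-3-yl)but-3-yn-1-ol | [Li]C#CC[C@@H](O[Li])c1ccoc1 | intermediate
13 | (5R)-5-(furan-3-yl)pent-2-yne-1,5-diol | OCC#CC[C@@H](O)c1ccoc1 | intermediate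
14 | (2E,5R)-5-(furan-3-yl)-2-(tributylstannyl)pent-2-ene-1,5-diol | CCCC[Sn](CCCC)(CCCC)/C(CO)=C/C[C@@H](O)c1ccoc1 | intermediate
15 | (2E,5R)-5-(furan-3-yl)-2-iodopent-2-ene-1,5-diol | I/C(CO)=C/C[C@@H](O)c1ccoc1 | intermediate
16 | 9-[(3E)-4-methyl-6-(2,6,6-trimethylcyclohex-1-en-1-yl)hex-3-en-1-yl]-9-borabicyclo[3.3.1]nonane | CC1=C(CC/C(C)=C/CCB2C3CCCC2CCC3)C(C)(C)CCC1 | intermediate
17 | (2Z,5R)-5-(furan-3-yl)-2-[(3E)-4-methyl-6-(2,6,6-trimethylcyclohex-1-en-1-yl)hex-3-en-1-yl]pent-2-ene-1,5-diol | CC1=C(CC/C(C)=C/CC/C(=C/C[C@@H](O)c2ccoc2)CO)C(C)(C)CCC1 | intermediate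
18 | furan endoperoxide of 17 (2,3,7-trioxabicyclo[2.2.1]hept-5-ene, mixture at the bridgeheads) | CC1=C(CC/C(C)=C/CC/C(=C/C[C@@H](O)C2=CC3OOC2O3)CO)C(C)(C)CCC1 | intermediate
19 | 5-hydroxy-4-[(1R,3Z,7E)-1-hydroxy-4-(hydroxymethyl)-8-methyl-10-(2,6,6-trimethylcyclohex-1-en-1-yl)deca-3,7-dien-1-yl]furan-2(5H)-one (both hemiacetal epimers) | CC1=C(CC/C(C)=C/CC/C(=C/C[C@@H](O)C2=CC(=O)OC2O)CO)C(C)(C)CCC1 | intermediate
20 | 4-[(1R,3Z,7E)-1-hydroxy-4-(hydroxymethyl)-8-methyl-10-(2,6,6-trimethylcyclohex-1-en-1-yl)deca-3,7-dien-1-yl]furan-2(5H)-one | CC1=C(CC/C(C)=C/CC/C(=C/C[C@@H](O)C2=CC(=O)OC2)CO)C(C)(C)CCC1 | target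

## Step count and risks

Total step count: 8. Longest linear sequence: 5 steps (1 → 4 → 6 → 8 → 17 → 20; the branch 9 → 11 → 13 → 15 → 17 → 20 is equally long).

The three steps most likely to fail:

Step 2 (acid cyclisation). The risk is a mixture of α/β/γ double‑bond isomers, or attack on the alkyne under superacid. The fallback closes the ring on a sulfone instead and sets out from 1. With sodium benzenesulfinate in DMF, 1 gives geranyl phenyl sulfone F1. Cyclisation in H2SO4–AcOH (the same proton‑triggered closure, with the sulfone favouring the tetrasubstituted olefin on equilibration) gives β‑cyclogeranyl phenyl sulfone F2. Its carbanion (n‑BuLi, THF, −78 °C) is alkylated with propargyl bromide to give {[1-(2,6,6-trimethylcyclohex-1-en-1-yl)but-3-yn-1-yl]sulfonyl}benzene F3. Pd‑catalysed reductive desulfonylation (PdCl2(dppp), LiBHEt3), which delivers hydride to the less hindered allyl terminus, comes back to the route at 6.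

Step 6 (hydrostannation). The risk is that the homopropargylic oxygen competes and tin goes to the wrong alkyne carbon. The fallback lets an ester fix the regiochemistry and a lactone fix the geometry, and sets out from 11. Oxidative methoxycarbonylation of the terminal alkyne (PdCl2 cat., CuCl2, NaOAc, CO, MeOH) gives methyl (5R)-5-(furan-3-yl)-5-hydroxypent-2-ynoate F4. Pd‑catalysed hydrostannation now places tin α to the ester, and the resulting Z‑hydroxy ester lactonises to (6R)-6-(furan-3-yl)-3-(tributylstannyl)-5,6-dihydro-2H-pyran-2-one F5. Iodine converts it to (6R)-6-(furan-3-yl)-3-iodo-5,6-dihydro-2H-pyran-2-one F6. B‑alkyl Suzuki coupling with 16 gives (6R)-6-(furan-3-yl)-3-[(3E)-4-methyl-6-(2,6,6-trimethylcyclohex-1-en-1-yl)hex-3-en-1-yl]-5,6-dihydro-2H-pyran-2-one F7. DIBAL‑H (CH2Cl2, −78 → 0 °C) opens the lactone to the Z‑diol and comes back to the route at 17.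

Step 8 (photooxygenation and reduction). The risk is ene reaction of singlet oxygen with the tetrasubstituted ring alkene or the trisubstituted alkene, or over‑reduction. The fallback forms the butenolide before the two halves are joined and sets out from 15. The same photooxygenation and NaBH4 sequence, now with no competing alkene, gives 4-[(1R,3E)-1,5-dihydroxy-4-iodopent-3-en-1-yl]furan-2(5H)-one F8. B‑alkyl Suzuki coupling with 16 under mild base (PdCl2(dppf), AsPh3, K3PO4, DMF–H2O, rt) comes back to the route at 20.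

## Further compounds

F1 | step 2 | geranyl phenyl sulfone, {[(2E)-3,7-dimethylocta-2,6-dien-1-yl]sulfonyl}benzene | CC(C)=CCC/C(C)=C/CS(=O)(=O)c1ccccc1
F2 | step 2 | β-cyclogeranyl phenyl sulfone, {[(2,6,6-trimethylcyclohex-1-en-1-yl)methyl]sulfonyl}benzene | CC1=C(CS(=O)(=O)c2ccccc2)C(C)(C)CCC1
F3 | step 2 | {[1-(2,6,6-trimethylcyclohex-1-en-1-yl)but-3-yn-1-yl]sulfonyl}benzene (racemic) | CC1=C(C(CC#C)S(=O)(=O)c2ccccc2)C(C)(C)CCC1
F4 | step 6 | methyl (5R)-5-(furan-3-yl)-5-hydroxypent-2-ynoate | COC(=O)C#CC[C@@H](O)c1ccoc1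
F5 | step 6 | (6R)-6-(furan-3-yl)-3-(tributylstannyl)-5,6-dihydro-2H-pyran-2-one | CCCC[Sn](CCCC)(CCCC)C1=CC[C@H](c2ccoc2)OC1=O
F6 | step 6 | (6R)-6-(furan-3-yl)-3-iodo-5,6-dihydro-2H-pyran-2-one | IC1=CC[C@H](c2ccoc2)OC1=O
F7 | step 6 | (6R)-6-(furan-3-yl)-3-[(3E)-4-methyl-6-(2,6,6-trimethylcyclohex-1-en-1-yl)hex-3-en-1-yl]-5,6-dihydro-2H-pyran-2-one | CC1=C(CC/C(C)=C/CCC2=CC[C@H](c3ccoc3)OC2=O)C(C)(C)CCC1
F8 | step 8 | 4-[(1R,3E)-1,5-dihydroxy-4-iodopent-3-en-1-yl]furan-2(5H)-one | I/C(CO)=C/C[C@@H](O)C1=CC(=O)OC1
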